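**Retrosynthetic overview**
1. Target 11 is 2,5-dibromo-3,6-bis(2,3,5-tribromo-4-hydroxyphenoxy)benzene-1,4-diol. BBr3 frees the central 1,4-diol from dimethyl ether 10 last, and the six outer-ring bromines of 10 come from bromination of bisphenol 9.
2. Key disconnection: the two C4'–OH bonds of 9, made by twofold para C–H hydroxylation of the bis(phenyl) ether 5 with phthaloyl peroxide 7.
3. Feature: in each outer ring the hydroxyl sits on C4', para to the ether oxygen on C1'. The central ring C1–C6 is hexasubstituted (two Br, two OMe, two OAr) and has no C–H bond, so only the outer rings can be oxygenated.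
4. Precursor 5 comes from bromanil 1: phenoxide displaces the bromides at C3 and C6 of the quinone, then reduction and O-methylation.
5. No ring of the target is built. The central ring comes from 1 and the outer rings from phenol 2; only the peroxide ring of reagent 7 is closed (step 4).

Key step: step 5

Remark: the target has no stereocentre, and its diaryl ether axes are taken to rotate freely, so no stereochemical element has to be set.

**Route**

Step 1
Reactants: 1 bromanil (2,3,5,6-tetrabromo-1,4-benzoquinone); 2 phenol
Product: 3 2,5-dibromo-3,6-diphenoxy-1,4-benzoquinone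
Conditions: 2 (2.05 equiv), K2CO3 (2.5 equiv), MeCN, 0 → 23 °C
Reagents that add atoms: none
Why: Addition–elimination (vinylogous nucleophilic acyl substitution) of phenoxide on the tetrahaloquinone, in which the first aryloxy group turns its own enone into a vinylogous ester and so sends the second phenoxide to the distal C=C carbon (2,5-pattern), while two equivalents at low temperature should stop the exchange at the bis(aryloxy) stage.

Step 2
Reactants: 3 2,5-dibromo-3,6-diphenoxy-1,4-benzoquinone
Product: 4 2,5-dibromo-3,6-diphenoxybenzene-1,4-diol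
Conditions: Na2S2O4 (3 equiv), EtOAc/H2O, 23 °C
Reagents that add atoms: none
Why: Dithionite reduction of a quinone to its hydroquinone is a two-electron, two-proton transfer that leaves aryl bromides and diaryl ethers untouched.

Step 3
Reactants: 4 2,5-dibromo-3,6-diphenoxybenzene-1,4-diol
Product: 5 1,4-dibromo-2,5-dimethoxy-3,6-diphenoxybenzene
Conditions: MeI (4 equiv), K2CO3 (3 equiv), DMF, 23 → 40 °C, argon
Reagents that add atoms: iodomethane, SMILES CI
Why: Williamson O-methylation of the two acidic hydroxyls, the only nucleophilic sites of a fully substituted ring, with air excluded so that the hydroquinone dianion is not re-oxidised.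

Step 4
Reactants: 6 phthaloyl chloride
Product: 7 phthaloyl peroxide (2,3-benzodioxine-1,4-dione)
Conditions: sodium percarbonate 2Na2CO3·3H2O2, CH2Cl2, 23 °C
Reagents that add atoms: sodium percarbonate (2Na2CO3·3H2O2, donor of the O–O unit), SMILES [Na+].[Na+].[Na+].[Na+].[O-]C([O-])=O.[O-]C([O-])=O.OO.OO.OO
Why: Twofold nucleophilic acyl substitution of the diacid chloride by hydrogen peroxide released from the percarbonate closes the six-membered cyclic diacyl peroxide while carbonate takes up the HCl; the shock-sensitive reagent is made in small batches, kept cold and used soon.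

Step 5
Reactants: 5 1,4-dibromo-2,5-dimethoxy-3,6-diphenoxybenzene; 7 phthaloyl peroxide
Product: 9 4,4'-[(2,5-dibromo-3,6-dimethoxy-1,4-phenylene)bis(oxy)]diphenol, via bis(hydrogen phthalate) ester 8 (not isolated)
Conditions: 7 (2.8 equiv), HFIP, 23 → 40 °C; then NaHCO3, MeOH/H2O, 40 °C
Reagents that add atoms: phthaloyl peroxide (compound 7), SMILES O=C1OOC(=O)c2ccccc12
Why: The cyclic diacyl peroxide, activated by hydrogen bonding to HFIP, attacks the electron-rich phenoxy π-system with its O–O bond in a reverse-rebound pathway: C–O bond formation gives a cyclohexadienyl radical paired with a carboxyl radical, and transfer of the hydrogen from the attacked carbon to that carboxylate restores aromaticity and leaves an aryl hydrogen phthalate, which bicarbonate in aqueous methanol cleaves to the phenol. This is the known metal-free arene C–H hydroxylation with phthaloyl peroxide, used here on both phenoxy rings of one molecule. No ring is closed and no stereocentre is formed. The step needs para over ortho attack on each phenoxy ring and outer-ring over central-ring attack: C4' is the most activated and least hindered carbon, the ortho carbon turned towards the hexasubstituted central ring is shielded by it, and the central ring has no C–H bond and is a poor donor because its methoxy and aryloxy groups are twisted out of conjugation and it carries two bromines. The acyloxy group put on a ring deactivates it against a second oxidation, and since the two phenoxy rings are electronically insulated from each other the second ring should react like the first.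

Step 6
Reactants: 9 4,4'-[(2,5-dibromo-3,6-dimethoxy-1,4-phenylene)bis(oxy)]diphenol
Product: 10 4,4'-[(2,5-dibromo-3,6-dimethoxy-1,4-phenylene)bis(oxy)]bis(2,3,6-tribromophenol)
Conditions: Br2 (6.2 equiv), Fe powder (5 mol %), AcOH, 20 → 60 °C
Reagents that add atoms: bromine, SMILES BrBr
Why: Electrophilic aromatic bromination takes the two positions ortho to each free hydroxyl first, the third bromine can then only enter ortho to the aryloxy oxygen at one of two equivalent sites, each bromine already present slows the next substitution strongly so that the last C–H of each ring should survive the measured amount of bromine, and the central ring has no position to brominate.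

Step 7
Reactants: 10 4,4'-[(2,5-dibromo-3,6-dimethoxy-1,4-phenylene)bis(oxy)]bis(2,3,6-tribromophenol)
Product: 11 2,5-dibromo-3,6-bis(2,3,5-tribromo-4-hydroxyphenoxy)benzene-1,4-diol
Conditions: BBr3 (8 equiv), CH2Cl2, −78 → 23 °C; then H2O, 0 °C, argon
Reagents that add atoms: none
Why: Lewis acid-mediated cleavage of the two aryl methyl ethers with BBr3 (bromide attacks the methyl of the O–B adduct) leaves diaryl ether bonds and aryl bromides intact, and hydrolysis of the aryl borates releases the central hydroquinone.

**Compound list**
1 | bromanil (2,3,5,6-tetrabromo-1,4-benzoquinone) | BrC1=C(Br)C(=O)C(Br)=C(Br)C1=O | starting material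
2 | phenol | Oc1ccccc1 | starting material
3 | 2,5-dibromo-3,6-diphenoxy-1,4-benzoquinone | O=C1C(Br)=C(Oc2ccccc2)C(=O)C(Br)=C1Oc1ccccc1 | intermediate
4 | 2,5-dibromo-3,6-diphenoxybenzene-1,4-diol | Oc1c(Br)c(Oc2ccccc2)c(O)c(Br)c1Oc1ccccc1 | intermediate
5 | 1,4-dibromo-2,5-dimethoxy-3,6-diphenoxybenzene | COc1c(Br)c(Oc2ccccc2)c(OC)c(Br)c1Oc1ccccc1 | intermediate
6 | phthaloyl chloride | O=C(Cl)c1ccccc1C(Cl)=O | starting material
7 | phthaloyl peroxide (2,3-benzodioxine-1,4-dione) | O=C1OOC(=O)c2ccccc12 | intermediate
8 | bis(hydrogen phthalate) ester of 9, formed in the flask (not isolated) | COc1c(Br)c(Oc2ccc(OC(=O)c3ccccc3C(=O)O)cc2)c(OC)c(Br)c1Oc1ccc(OC(=O)c2ccccc2C(=O)O)cc1 | intermediate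
9 | 4,4'-[(2,5-dibromo-3,6-dimethoxy-1,4-phenylene)bis(oxy)]diphenol | COc1c(Br)c(Oc2ccc(O)cc2)c(OC)c(Br)c1Oc1ccc(O)cc1 | intermediate
10 | 4,4'-[(2,5-dibromo-3,6-dimethoxy-1,4-phenylene)bis(oxy)]bis(2,3,6-tribromophenol) | COc1c(Br)c(Oc2cc(Br)c(O)c(Br)c2Br)c(OC)c(Br)c1Oc1cc(Br)c(O)c(Br)c1Br | intermediate
11 | 2,5-dibromo-3,6-bis(2,3,5-tribromo-4-hydroxyphenoxy)benzene-1,4-diol | Oc1c(Br)cc(Oc2c(O)c(Br)c(Oc3cc(Br)c(O)c(Br)c3Br)c(O)c2Br)c(Br)c1Br | target

**Step count**
Total: 7 steps. Longest linear sequence: 6 steps (1, 2, 3, 5, 6, 7); step 4 is a one-step side branch that makes the oxidant.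

**Steps most likely to fail**

Step 5 (key step). The peroxide may attack the ortho carbon that is turned away from the central ring instead of C4', the reaction may stall after one ring, or ipso attack on the central ring may lead to oxidative loss of a methyl group. The fallback sets out from 5 and comes back at 9, replacing the direct C–H oxygenation by halogenation, borylation and oxidation. Para-iodination of both phenoxy rings with N-iodosuccinimide and trifluoroacetic acid in MeCN at 23 °C should give 1,4-dibromo-2,5-bis(4-iodophenoxy)-3,6-dimethoxybenzene F1. Miyaura borylation (B2pin2, PdCl2(dppf), KOAc, 1,4-dioxane, 80 °C) should take the unhindered C–I bonds in preference to the doubly ortho-substituted C–Br bonds of the central ring and give the bis(pinacol boronate) F2. Oxidation with H2O2 and NaOH in THF/H2O at 0 °C then returns bisphenol 9.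

Step 6. The third substitution on each ring, ortho to the ether on an already dibrominated phenol, is slow. Ipso attack of bromine at the ether-bearing carbon para to the hydroxyl, with oxidative cleavage of the diaryl ether, or stalling at mixed degrees of bromination may take over. The fallback sets out from 1 and comes back at 10; it brings the bromine ortho to the ether in with the phenol, so that only the fast positions ortho to hydroxyl remain. Steps 1 to 3 are repeated with 2-bromophenol: K2CO3 in MeCN should give 2,5-dibromo-3,6-bis(2-bromophenoxy)-1,4-benzoquinone F3, Na2S2O4 should reduce it to 2,5-dibromo-3,6-bis(2-bromophenoxy)benzene-1,4-diol F4, and MeI with K2CO3 should give 1,4-dibromo-2,5-bis(2-bromophenoxy)-3,6-dimethoxybenzene F5. Phthaloyl peroxide 7 in HFIP should then oxidise the C–H para to each ether oxygen through the bis(hydrogen phthalate) F6, which is hydrolysed without isolation to 4,4'-[(2,5-dibromo-3,6-dimethoxy-1,4-phenylene)bis(oxy)]bis(3-bromophenol) F7. Br2 (4 equiv) in AcOH at 20 °C should brominate only the two positions ortho to each hydroxyl and deliver 10.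

Step 1. Phenoxide may go on to displace a third and fourth bromide, or may transfer an electron to the strongly oxidising haloquinone, so that reduction of the quinone and phenol coupling compete with substitution. The fallback sets out from 1 and comes back at 5, introducing the two kinds of oxygen substituent in the reverse order. NaOMe (2 equiv) in MeOH at 0 °C should give 2,5-dibromo-3,6-dimethoxy-1,4-benzoquinone F8, and Na2S2O4 in EtOAc/H2O should reduce it to 2,5-dibromo-3,6-dimethoxybenzene-1,4-diol F9. 2-(Trimethylsilyl)phenyl trifluoromethanesulfonate and CsF in MeCN at 23 °C generate benzyne F10 in the flask, which should O-phenylate both hydroxyls by aryne addition and protonation to give 5.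

**Further compounds**
F1 | step 5 | 1,4-dibromo-2,5-bis(4-iodophenoxy)-3,6-dimethoxybenzene | COc1c(Br)c(Oc2ccc(I)cc2)c(OC)c(Br)c1Oc1ccc(I)cc1
F2 | step 5 | 2,2'-{[(2,5-dibromo-3,6-dimethoxy-1,4-phenylene)bis(oxy)]bis(4,1-phenylene)}bis(4,4,5,5-tetramethyl-1,3,2-dioxaborolane) | COc1c(Br)c(Oc2ccc(B3OC(C)(C)C(C)(C)O3)cc2)c(OC)c(Br)c1Oc1ccc(B2OC(C)(C)C(C)(C)O2)cc1
F3 | step 6 | 2,5-dibromo-3,6-bis(2-bromophenoxy)-1,4-benzoquinone | O=C1C(Br)=C(Oc2ccccc2Br)C(=O)C(Br)=C1Oc1ccccc1Br
F4 | step 6 | 2,5-dibromo-3,6-bis(2-bromophenoxy)benzene-1,4-diol | Oc1c(Br)c(Oc2ccccc2Br)c(O)c(Br)c1Oc1ccccc1Br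
F5 | step 6 | 1,4-dibromo-2,5-bis(2-bromophenoxy)-3,6-dimethoxybenzene | COc1c(Br)c(Oc2ccccc2Br)c(OC)c(Br)c1Oc1ccccc1Br
F6 | step 6 | bis(hydrogen phthalate) ester of F7 (not isolated) | COc1c(Br)c(Oc2ccc(OC(=O)c3ccccc3C(=O)O)cc2Br)c(OC)c(Br)c1Oc1ccc(OC(=O)c2ccccc2C(=O)O)cc1Br
F7 | step 6 | 4,4'-[(2,5-dibromo-3,6-dimethoxy-1,4-phenylene)bis(oxy)]bis(3-bromophenol) | COc1c(Br)c(Oc2ccc(O)cc2Br)c(OC)c(Br)c1Oc1ccc(O)cc1Br
F8 | step 1 | 2,5-dibromo-3,6-dimethoxy-1,4-benzoquinone | COC1=C(Br)C(=O)C(OC)=C(Br)C1=O
F9 | step 1 | 2,5-dibromo-3,6-dimethoxybenzene-1,4-diol | COc1c(Br)c(O)c(OC)c(Br)c1O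
F10 | step 1 | benzyne (not isolated) | C1#CC=CC=C1
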